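**Plan**

- Labdane numbers are used for all compounds: decalin C1–C10 (ring fusion C5/C10), C20 on C10, C18/C19 on C4, C17 on C8, ring C = C8–O–C15–C14–C13(C16)–C12–C11–C9. The enabling feature is that quaternary C10 lies para to C3 in ring A and carries C9 with its branch C11–C12. Ring A can therefore begin as a 3-substituted 2,4-dimethylphenol whose para carbon closes ring B onto an allyl unit C9–C11–C12.
- Cuts, in retrosynthetic order: epoxide oxygen at C13/C14; C13=C14 (metathesis); C12–C13; O–C15; C8–O and C8–C17; C3–Br; C4–C19; C9–C10 (ring B); then C9–C11, C8–C9, C7–C8 and C5–C6 of the chain.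
- Forward order: arene (future ring A) → chain C6–C12 with C8 masked as a dioxolane → ring B by palladium → ring A reduced, gem-dimethylated and brominated → C8 carbinol → ring C by metathesis → epoxide.
- Stereochemistry: C9 from the chiral palladium catalyst and C10 from the chair-like closure; C5 from protonation in the Li/NH3 reduction; C3 from axial hydrogen delivery to an α-bromo radical; C8 from attack anti to the C10 methyl; C13/C14 from peripheral peracid attack on the oxocene.

Key step: step 10

Remark: 1 is taken as purchasable. The sense of induction of the ligand in step 10 is not assigned in advance. CIP descriptors at C9 and C10 change along the route only because priorities change; the geometry is that of the SMILES.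

**Route**

Step 1
Reactants: 1 3-bromo-2,4-dimethylaniline
Product: 3 3-bromo-2,4-dimethylphenol, via arenediazonium hydrogensulfate 2 (not isolated)
Conditions: NaNO2, aq. H2SO4, 0 °C; then aq. H2SO4, 100 °C
Reagents that add atoms: water, O
Why: Diazotisation and thermal hydrolysis of the diazonium salt (phenol synthesis from an arylamine) should replace NH2 by OH and leave the flanked aryl bromide untouched.

Step 2
Reactants: 3 3-bromo-2,4-dimethylphenol
Product: 4 (3-bromo-2,4-dimethylphenoxy)triisopropylsilane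
Conditions: i-Pr3SiCl, imidazole, DMF, rt
Reagents that add atoms: chlorotriisopropylsilane, CC(C)[Si](Cl)(C(C)C)C(C)C
Why: Imidazole-assisted silylation masks the acidic phenol for the organometallic steps with a group that tolerates acid and is later removed by fluoride.

Step 3
Reactants: 4 (3-bromo-2,4-dimethylphenoxy)triisopropylsilane; 5 oxirane
Product: 7 2-[2,6-dimethyl-3-(triisopropylsilyloxy)phenyl]ethanol, via aryllithium 6 (not isolated)
Conditions: n-BuLi, THF, −78 °C; then 5, BF3·OEt2, −78 °C
Reagents that add atoms: none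
Why: Bromine–lithium exchange gives the 2,6-disubstituted aryllithium, which opens BF3-activated oxirane (epoxide opening by an organolithium) to add C6 and C7.

Step 4
Reactants: 7 2-[2,6-dimethyl-3-(triisopropylsilyloxy)phenyl]ethanol
Product: 8 [3-(2-bromoethyl)-2,4-dimethylphenoxy]triisopropylsilane
Conditions: CBr4, PPh3, CH2Cl2, 0 °C
Reagents that add atoms: carbon tetrabromide, BrC(Br)(Br)Br
Why: The Appel reaction converts the primary alcohol into the bromide under neutral conditions that spare the aryl silyl ether.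

Step 5
Reactants: 8 [3-(2-bromoethyl)-2,4-dimethylphenoxy]triisopropylsilane; 9 diethyl oxalate
Product: 11 ethyl 4-[2,6-dimethyl-3-(triisopropylsilyloxy)phenyl]-2-oxobutanoate, via Grignard reagent 10 (not isolated)
Conditions: Mg, THF, rt; then added to 9 (2 equiv), THF, −78 °C
Reagents that add atoms: none
Why: Inverse addition of the Grignard reagent to excess diethyl oxalate at low temperature (Grignard acylation to an α-keto ester) should stop after one addition, because the tetrahedral adduct survives until work-up, and adds C8 and C9.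

Step 6
Reactants: 11 ethyl 4-[2,6-dimethyl-3-(triisopropylsilyloxy)phenyl]-2-oxobutanoate
Product: 12 ethyl 2-{2-[2,6-dimethyl-3-(triisopropylsilyloxy)phenyl]ethyl}-1,3-dioxolane-2-carboxylate
Conditions: Me3SiOCH2CH2OSiMe3, Me3SiOTf (cat.), CH2Cl2, −78 to −20 °C
Reagents that add atoms: 1,2-bis(trimethylsilyloxy)ethane, C[Si](C)(C)OCCO[Si](C)(C)C
Why: Silyl-transfer ketalisation should convert the electrophilic α-keto group into the dioxolane without cleaving the aryl silyl ether, which makes C8 an achiral, non-enolisable spectator.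

Step 7
Reactants: 12 ethyl 2-{2-[2,6-dimethyl-3-(triisopropylsilyloxy)phenyl]ethyl}-1,3-dioxolane-2-carboxylate
Product: 13 2-{2-[2,6-dimethyl-3-(triisopropylsilyloxy)phenyl]ethyl}-1,3-dioxolane-2-carbaldehyde
Conditions: i-Bu2AlH, CH2Cl2, −78 °C
Reagents that add atoms: none
Why: Low-temperature hydride reduction of the α,α-dialkoxy ester (partial ester reduction) should stop at the chelated hemiacetal aluminate and give the aldehyde on work-up.

Step 8
Reactants: 13 2-{2-[2,6-dimethyl-3-(triisopropylsilyloxy)phenyl]ethyl}-1,3-dioxolane-2-carbaldehyde; 14 vinylmagnesium bromide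
Product: 16 racemic 1-(2-{2-[2,6-dimethyl-3-(triisopropylsilyloxy)phenyl]ethyl}-1,3-dioxolan-2-yl)prop-2-en-1-yl methyl carbonate, via magnesium alkoxide 15 (not isolated)
Conditions: 14, THF, −78 °C; then ClCO2Me, −78 to 0 °C
Reagents that add atoms: methyl chloroformate, COC(=O)Cl
Why: Grignard addition to the non-enolisable aldehyde adds C11 and C12, and acylation of the alkoxide in the same flask gives the branched allylic carbonate, whose C9 configuration is erased on ionisation.

Step 9
Reactants: 16 racemic 1-(2-{2-[2,6-dimethyl-3-(triisopropylsilyloxy)phenyl]ethyl}-1,3-dioxolan-2-yl)prop-2-en-1-yl methyl carbonate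
Product: 17 racemic 1-{2-[2-(3-hydroxy-2,6-dimethylphenyl)ethyl]-1,3-dioxolan-2-yl}prop-2-en-1-yl methyl carbonate
Conditions: Bu4NF, AcOH, THF, 0 °C
Reagents that add atoms: none
Why: Buffered fluoride should cleave the phenolic silyl ether (desilylation) much faster than it attacks the alkyl carbonate, freeing the nucleophile for ring closure.

Step 10
Reactants: 17 racemic 1-{2-[2-(3-hydroxy-2,6-dimethylphenyl)ethyl]-1,3-dioxolan-2-yl}prop-2-en-1-yl methyl carbonate
Product: 18 (9S,10S)-8,8-ethylenedioxy-4,10-dimethyl-9-vinyldecalin-1,4-dien-3-one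
Conditions: Pd2(dba)3·CHCl3 (2.5 mol %), trans-N,N′-bis[2-(diphenylphosphino)benzoyl]cyclohexane-1,2-diamine (7.5 mol %; ligand enantiomer chosen for the (9S,10S)-dienone), CH2Cl2 (0.01 M), rt
Reagents that add atoms: none
Why: Proposed new method: zerovalent palladium ionises the allylic carbonate with loss of CO2 and methoxide, which deprotonates the phenol, and the para carbon C10 of the phenoxide attacks the C9 terminus of the C9–C11–C12 π-allyl unit on the face opposite the metal (intramolecular Tsuji–Trost alkylation run as a dearomatisation). The closest known reactions are palladium- and iridium-catalysed enantioselective intramolecular allylic dearomatisations of para-tethered phenols to spirocyclohexadienones; a fused closure from a meta tether onto a methyl-bearing para carbon has not been shown. Ring B closes in a 6-exo mode because C8 lies outside the allyl unit, so C9 is the only terminus in reach (C12 would need an eight-membered ring); an allyl unit with C8 as its central carbon would instead offer a second six-membered closure at its CH2 terminus, which is why C8 is carried as a dioxolane, whose gem-dialkoxy substitution also favours cyclisation (Thorpe–Ingold effect). C9 should be set by the ligand, since the diastereomeric π-allyl complexes interconvert through the unsubstituted C12 terminus faster than they cyclise, and C10 should be set relative to C9 by a chair-like transition state in which the allyl unit points away from the arene, placing the vinyl group equatorial and cis to the C10 methyl. The step needs carbon rather than oxygen attack and para (C10) rather than ortho (C4) attack: oxygen would have to close an eight- or ten-membered ring, C4 is flanked by the phenoxide oxygen and the tether-bearing C5 and would give the less stable linearly conjugated dienone, and high dilution suppresses intermolecular O-allylation.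

Step 11
Reactants: 18 (9S,10S)-8,8-ethylenedioxy-4,10-dimethyl-9-vinyldecalin-1,4-dien-3-one
Product: 19 (9S,10S)-8,8-ethylenedioxy-4,10-dimethyl-9-vinyldecal-4-en-3-one
Conditions: Cu(OAc)2 (5 mol %), 1,2-bis(diphenylphosphino)benzene (5 mol %), (MeO)2MeSiH, t-BuOH, toluene, 0 °C to rt
Reagents that add atoms: none
Why: Copper hydride generated from the silane should add hydride to C1, the only unhindered β-carbon (1,4-reduction of a cyclohexadienone), while the tetrasubstituted C4=C5 enone and the isolated vinyl group do not react and t-BuOH protonates the copper enolate.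

Step 12
Reactants: 19 (9S,10S)-8,8-ethylenedioxy-4,10-dimethyl-9-vinyldecal-4-en-3-one
Product: 21 (5S,9S,10R)-8,8-ethylenedioxy-4,4,10-trimethyl-9-vinyldecalin-3-one, via lithium enolate 20 (not isolated)
Conditions: Li, NH3(l)/THF, t-BuOH (1 equiv), −78 °C; isoprene; then MeI, −78 to −33 °C
Reagents that add atoms: iodomethane, CI
Why: In this Stork reductive alkylation, lithium in ammonia reduces the enone to the C3 enolate, axial protonation at C5 sets the trans ring fusion, and the regiodefined enolate is methylated at C4 to complete the gem-dimethyl group.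

Step 13
Reactants: 21 (5S,9S,10R)-8,8-ethylenedioxy-4,4,10-trimethyl-9-vinyldecalin-3-one
Product: 23 (5S,9S,10R)-8,8-ethylenedioxy-4,4,10-trimethyl-9-vinyldecal-2-en-3-yl trifluoromethanesulfonate, via potassium enolate 22 (not isolated)
Conditions: KN(SiMe3)2, THF, −78 °C; then PhNTf2, −78 to 0 °C
Reagents that add atoms: N-phenylbis(trifluoromethanesulfonimide), O=S(=O)(N(c1ccccc1)S(=O)(=O)C(F)(F)F)C(F)(F)F
Why: Deprotonation can only occur at C2, and O-sulfonylation of the enolate (enol triflate formation) fixes the C2=C3 double bond.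

Step 14
Reactants: 23 (5S,9S,10R)-8,8-ethylenedioxy-4,4,10-trimethyl-9-vinyldecal-2-en-3-yl trifluoromethanesulfonate
Product: 24 (5S,9S,10R)-3-bromo-8,8-ethylenedioxy-4,4,10-trimethyl-9-vinyldecal-2-ene
Conditions: Ni(cod)2 (10 mol %), LiBr, DMA/THF, rt
Reagents that add atoms: lithium bromide, [Li+].[Br-]
Why: Nickel-catalysed halide exchange of the enol triflate (oxidative addition, triflate–bromide exchange at nickel, reductive elimination) should give the alkenyl bromide with the double bond in place and the terminal olefin untouched.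

Step 15
Reactants: 24 (5S,9S,10R)-3-bromo-8,8-ethylenedioxy-4,4,10-trimethyl-9-vinyldecal-2-ene
Product: 26 2-[(5S,9S,10R)-3-bromo-8,8-ethylenedioxy-4,4,10-trimethyldecal-2-en-9-yl]ethanol, via alkylborane 25 (not isolated)
Conditions: 9-BBN-H, THF, 0 °C to rt; then NaOH, H2O2, 0 °C
Reagents that add atoms: hydrogen peroxide, OO
Why: In this hydroboration–oxidation, 9-BBN should add to the terminal vinyl group with boron at C12 and ignore the hindered, electron-poor alkenyl bromide, and alkaline peroxide then oxidises the C–B bond.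

Step 16
Reactants: 26 2-[(5S,9S,10R)-3-bromo-8,8-ethylenedioxy-4,4,10-trimethyldecal-2-en-9-yl]ethanol
Product: 27 tert-butyl{2-[(5S,9S,10R)-3-bromo-8,8-ethylenedioxy-4,4,10-trimethyldecal-2-en-9-yl]ethoxy}diphenylsilane
Conditions: t-BuPh2SiCl, imidazole, DMF, rt
Reagents that add atoms: tert-butyl(chloro)diphenylsilane, CC(C)(C)[Si](Cl)(c1ccccc1)c1ccccc1
Why: Silylation with the acid-stable tert-butyldiphenylsilyl group protects C12–OH through the ketal hydrolysis and keeps it from cyclising onto C8.

Step 17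
Reactants: 27 tert-butyl{2-[(5S,9S,10R)-3-bromo-8,8-ethylenedioxy-4,4,10-trimethyldecal-2-en-9-yl]ethoxy}diphenylsilane
Product: 28 tert-butyl{2-[(3R,5S,9S,10R)-3-bromo-8,8-ethylenedioxy-4,4,10-trimethyldecalin-9-yl]ethoxy}diphenylsilane
Conditions: Co(acac)2, t-BuOOH, Et3SiH, 1,4-cyclohexadiene, n-PrOH, rt
Reagents that add atoms: none
Why: Cobalt-hydride hydrogen-atom-transfer hydrogenation of the alkenyl halide should add H to C2 (avoiding a β-bromo radical and loss of bromine), and the α-bromo C3 radical should take its second hydrogen from 1,4-cyclohexadiene on the axial face anti to the axial C4 methyl, leaving bromine equatorial and cis to the C10 methyl.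

Step 18
Reactants: 28 tert-butyl{2-[(3R,5S,9S,10R)-3-bromo-8,8-ethylenedioxy-4,4,10-trimethyldecalin-9-yl]ethoxy}diphenylsilane
Product: 29 (3R,5S,9S,10R)-3-bromo-9-[2-(tert-butyldiphenylsilyloxy)ethyl]-4,4,10-trimethyldecalin-8-one
Conditions: 1 M HCl, THF, 40 °C
Reagents that add atoms: water, O
Why: Aqueous acid should hydrolyse the dioxolane (ketal hydrolysis) while the silyl ether and the secondary bromide are stable, and C9 keeps its thermodynamically preferred equatorial side chain.

Step 19
Reactants: 29 (3R,5S,9S,10R)-3-bromo-9-[2-(tert-butyldiphenylsilyloxy)ethyl]-4,4,10-trimethyldecalin-8-one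
Product: 30 tert-butyl{2-[(3R,5S,9R,10S)-3-bromo-4,4,10-trimethyl-8-methylenedecalin-9-yl]ethoxy}diphenylsilane
Conditions: Ph3PCH3Br, KOt-Bu, THF, rt to 50 °C
Reagents that add atoms: methyltriphenylphosphonium bromide, C[P+](c1ccccc1)(c1ccccc1)c1ccccc1.[Br-]
Why: Wittig methylenation of the hindered C8 ketone installs C17, any base-induced epimerisation at C9 favours the desired equatorial side chain, and the equatorial bromide has no anti-periplanar hydrogen for elimination.

Step 20
Reactants: 30 tert-butyl{2-[(3R,5S,9R,10S)-3-bromo-4,4,10-trimethyl-8-methylenedecalin-9-yl]ethoxy}diphenylsilane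
Product: 31 (3R,5S,8S,9S,10R)-3-bromo-9-[2-(tert-butyldiphenylsilyloxy)ethyl]-4,4,10-trimethylspiro[decalin-8,2′-oxirane]
Conditions: mCPBA, NaHCO3, CH2Cl2, 0 °C
Reagents that add atoms: 3-chloroperoxybenzoic acid, OOC(=O)c1cccc(Cl)c1
Why: Prilezhaev epoxidation on the face of the exocyclic olefin away from the axial C10 methyl, the usual course for 8(17)-labdenes, should place the C8 oxygen equatorial.

Step 21
Reactants: 31 (3R,5S,8S,9S,10R)-3-bromo-9-[2-(tert-butyldiphenylsilyloxy)ethyl]-4,4,10-trimethylspiro[decalin-8,2′-oxirane]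
Product: 32 (3R,5S,8S,9S,10R)-3-bromo-9-[2-(tert-butyldiphenylsilyloxy)ethyl]-4,4,8,10-tetramethyldecalin-8-ol
Conditions: LiEt3BH, THF, 0 °C
Reagents that add atoms: none
Why: Hydride should open the spiro-epoxide at its unhindered CH2 terminus (SN2 epoxide reduction), leaving the C8–O bond and the C8 configuration untouched, while the neopentyl equatorial bromide is inert to substitution.

Step 22
Reactants: 32 (3R,5S,8S,9S,10R)-3-bromo-9-[2-(tert-butyldiphenylsilyloxy)ethyl]-4,4,8,10-tetramethyldecalin-8-ol; 33 allyl bromide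
Product: 34 {2-[(3R,5S,8S,9S,10R)-8-allyloxy-3-bromo-4,4,8,10-tetramethyldecalin-9-yl]ethoxy}(tert-butyl)diphenylsilane
Conditions: KH, 18-crown-6 (cat.), 33, THF, 0 °C to rt
Reagents that add atoms: none
Why: In this Williamson etherification the crown-ether-activated potassium alkoxide of the tertiary alcohol should be alkylated by the reactive allylic bromide, while the equatorial C3 bromide resists substitution and elimination.

Step 23
Reactants: 34 {2-[(3R,5S,8S,9S,10R)-8-allyloxy-3-bromo-4,4,8,10-tetramethyldecalin-9-yl]ethoxy}(tert-butyl)diphenylsilane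
Product: 35 2-[(3R,5S,8S,9S,10R)-8-allyloxy-3-bromo-4,4,8,10-tetramethyldecalin-9-yl]ethanol
Conditions: Bu4NF, THF, rt
Reagents that add atoms: none
Why: Fluoride should cleave the silyl ether (desilylation) without affecting the allyl ether or the alkyl bromide.

Step 24
Reactants: 35 2-[(3R,5S,8S,9S,10R)-8-allyloxy-3-bromo-4,4,8,10-tetramethyldecalin-9-yl]ethanol
Product: 36 (3R,5S,8S,9S,10R)-8-allyloxy-3-bromo-9-(2-iodoethyl)-4,4,8,10-tetramethyldecalin
Conditions: I2, PPh3, imidazole, CH2Cl2, 0 °C
Reagents that add atoms: iodine, II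
Why: Appel-type iodination of the primary alcohol gives the iodide, which is kept cold and used at once so that the neighbouring ether oxygen does not displace it.

Step 25
Reactants: 36 (3R,5S,8S,9S,10R)-8-allyloxy-3-bromo-9-(2-iodoethyl)-4,4,8,10-tetramethyldecalin; 37 isopropenylmagnesium bromide
Product: 38 (3R,5S,8S,9S,10R)-8-allyloxy-3-bromo-4,4,8,10-tetramethyl-9-(3-methylbut-3-enyl)decalin
Conditions: 37, Li2CuCl4 (cat.), THF, −20 to 0 °C
Reagents that add atoms: none
Why: Copper-catalysed coupling of the alkenyl Grignard reagent with the primary iodide forms C12–C13 and should be far faster than any reaction at the hindered secondary bromide.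

Step 26
Reactants: 38 (3R,5S,8S,9S,10R)-8-allyloxy-3-bromo-4,4,8,10-tetramethyl-9-(3-methylbut-3-enyl)decalin
Product: 39 (3R,5S,8S,9S,10R,13Z)-3-bromo-8,15-epoxylabd-13-ene
Conditions: second-generation Grubbs catalyst (H2IMes)(PCy3)Cl2Ru=CHPh (10 mol %), CH2Cl2 (2 mM), 40 °C
Reagents that add atoms: none
Why: Ring-closing metathesis should join the allyl ether and the 1,1-disubstituted olefin into the eight-membered cyclic ether, helped by the gauche disposition of the two chains on adjacent carbons of the rigid decalin, and the ring size enforces the Z olefin.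

Step 27
Reactants: 39 (3R,5S,8S,9S,10R,13Z)-3-bromo-8,15-epoxylabd-13-ene
Product: 40 (3R,5S,8S,9S,10R,13S,14R)-3-bromo-8,15:13,14-diepoxylabdane
Conditions: mCPBA, NaHCO3, CH2Cl2, 0 °C
Reagents that add atoms: 3-chloroperoxybenzoic acid, OOC(=O)c1cccc(Cl)c1
Why: In this Prilezhaev epoxidation the axial C8 and C10 methyls should hold the O–C15 and C11–C12 bonds on the opposite side of the decalin, so the Z olefin hangs below ring B with only its outer face exposed, and peripheral attack there gives the cis-epoxide with the (13S,14R) configuration.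

**Compound list**

1 | 3-bromo-2,4-dimethylaniline | Cc1ccc(N)c(C)c1Br | starting material
2 | 3-bromo-2,4-dimethylbenzenediazonium hydrogensulfate | Cc1ccc([N+]#N)c(C)c1Br.OS(=O)(=O)[O-] | intermediate
3 | 3-bromo-2,4-dimethylphenol | Cc1ccc(O)c(C)c1Br | intermediate
4 | (3-bromo-2,4-dimethylphenoxy)triisopropylsilane | Cc1ccc(O[Si](C(C)C)(C(C)C)C(C)C)c(C)c1Br | intermediate
5 | oxirane (ethylene oxide) | C1CO1 | starting material
6 | [2,6-dimethyl-3-(triisopropylsilyloxy)phenyl]lithium | Cc1ccc(O[Si](C(C)C)(C(C)C)C(C)C)c(C)c1[Li] | intermediate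
7 | 2-[2,6-dimethyl-3-(triisopropylsilyloxy)phenyl]ethanol | Cc1ccc(O[Si](C(C)C)(C(C)C)C(C)C)c(C)c1CCO | intermediate
8 | [3-(2-bromoethyl)-2,4-dimethylphenoxy]triisopropylsilane | Cc1ccc(O[Si](C(C)C)(C(C)C)C(C)C)c(C)c1CCBr | intermediate
9 | diethyl oxalate | CCOC(=O)C(=O)OCC | starting material
10 | {2-[2,6-dimethyl-3-(triisopropylsilyloxy)phenyl]ethyl}magnesium bromide | Cc1ccc(O[Si](C(C)C)(C(C)C)C(C)C)c(C)c1CC[Mg]Br | intermediate
11 | ethyl 4-[2,6-dimethyl-3-(triisopropylsilyloxy)phenyl]-2-oxobutanoate | Cc1ccc(O[Si](C(C)C)(C(C)C)C(C)C)c(C)c1CCC(=O)C(=O)OCC | intermediate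
12 | ethyl 2-{2-[2,6-dimethyl-3-(triisopropylsilyloxy)phenyl]ethyl}-1,3-dioxolane-2-carboxylate | Cc1ccc(O[Si](C(C)C)(C(C)C)C(C)C)c(C)c1CCC1(OCCO1)C(=O)OCC | intermediate
13 | 2-{2-[2,6-dimethyl-3-(triisopropylsilyloxy)phenyl]ethyl}-1,3-dioxolane-2-carbaldehyde | Cc1ccc(O[Si](C(C)C)(C(C)C)C(C)C)c(C)c1CCC1(OCCO1)C=O | intermediate
14 | vinylmagnesium bromide | C=C[Mg]Br | starting material
15 | bromomagnesium alkoxide of racemic 1-(2-{2-[2,6-dimethyl-3-(triisopropylsilyloxy)phenyl]ethyl}-1,3-dioxolan-2-yl)prop-2-en-1-ol | Cc1ccc(O[Si](C(C)C)(C(C)C)C(C)C)c(C)c1CCC1(OCCO1)C(O[Mg]Br)C=C | intermediate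
16 | racemic 1-(2-{2-[2,6-dimethyl-3-(triisopropylsilyloxy)phenyl]ethyl}-1,3-dioxolan-2-yl)prop-2-en-1-yl methyl carbonate | Cc1ccc(O[Si](C(C)C)(C(C)C)C(C)C)c(C)c1CCC1(OCCO1)C(OC(=O)OC)C=C | intermediate
17 | racemic 1-{2-[2-(3-hydroxy-2,6-dimethylphenyl)ethyl]-1,3-dioxolan-2-yl}prop-2-en-1-yl methyl carbonate | Cc1ccc(O)c(C)c1CCC1(OCCO1)C(OC(=O)OC)C=C | intermediate
18 | (9S,10S)-8,8-ethylenedioxy-4,10-dimethyl-9-vinyldecalin-1,4-dien-3-one (ring A cross-conjugated dienone, vinyl cis to the C10 methyl) | CC1=C2CCC3(OCCO3)[C@@H](C=C)[C@]2(C)C=CC1=O | intermediate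
19 | (9S,10S)-8,8-ethylenedioxy-4,10-dimethyl-9-vinyldecal-4-en-3-one | CC1=C2CCC3(OCCO3)[C@@H](C=C)[C@]2(C)CCC1=O | intermediate
20 | lithium (5S,9S,10R)-8,8-ethylenedioxy-4,10-dimethyl-9-vinyldecal-3-en-3-olate (trans-fused) | [Li+].CC1=C([O-])CC[C@]2(C)[C@@H]1CCC1(OCCO1)[C@H]2C=C | intermediate
21 | (5S,9S,10R)-8,8-ethylenedioxy-4,4,10-trimethyl-9-vinyldecalin-3-one (trans-fused) | CC1(C)C(=O)CC[C@]2(C)[C@@H]1CCC1(OCCO1)[C@H]2C=C | intermediate
22 | potassium (5S,9S,10R)-8,8-ethylenedioxy-4,4,10-trimethyl-9-vinyldecal-2-en-3-olate | [K+].CC1(C)C([O-])=CC[C@]2(C)[C@@H]1CCC1(OCCO1)[C@H]2C=C | intermediate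
23 | (5S,9S,10R)-8,8-ethylenedioxy-4,4,10-trimethyl-9-vinyldecal-2-en-3-yl trifluoromethanesulfonate | CC1(C)C(OS(=O)(=O)C(F)(F)F)=CC[C@]2(C)[C@@H]1CCC1(OCCO1)[C@H]2C=C | intermediate
24 | (5S,9S,10R)-3-bromo-8,8-ethylenedioxy-4,4,10-trimethyl-9-vinyldecal-2-ene | CC1(C)C(Br)=CC[C@]2(C)[C@@H]1CCC1(OCCO1)[C@H]2C=C | intermediate
25 | 9-{2-[(5S,9S,10R)-3-bromo-8,8-ethylenedioxy-4,4,10-trimethyldecal-2-en-9-yl]ethyl}-9-borabicyclo[3.3.1]nonane | CC1(C)C(Br)=CC[C@]2(C)[C@@H]1CCC1(OCCO1)[C@H]2CCB1C2CCCC1CCC2 | intermediate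
26 | 2-[(5S,9S,10R)-3-bromo-8,8-ethylenedioxy-4,4,10-trimethyldecal-2-en-9-yl]ethanol | CC1(C)C(Br)=CC[C@]2(C)[C@@H]1CCC1(OCCO1)[C@H]2CCO | intermediate
27 | tert-butyl{2-[(5S,9S,10R)-3-bromo-8,8-ethylenedioxy-4,4,10-trimethyldecal-2-en-9-yl]ethoxy}diphenylsilane | CC1(C)C(Br)=CC[C@]2(C)[C@@H]1CCC1(OCCO1)[C@H]2CCO[Si](c1ccccc1)(c1ccccc1)C(C)(C)C | intermediate
28 | tert-butyl{2-[(3R,5S,9S,10R)-3-bromo-8,8-ethylenedioxy-4,4,10-trimethyldecalin-9-yl]ethoxy}diphenylsilane (Br equatorial) | CC1(C)[C@H](Br)CC[C@]2(C)[C@@H]1CCC1(OCCO1)[C@H]2CCO[Si](c1ccccc1)(c1ccccc1)C(C)(C)C | intermediate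
29 | (3R,5S,9S,10R)-3-bromo-9-[2-(tert-butyldiphenylsilyloxy)ethyl]-4,4,10-trimethyldecalin-8-one | CC1(C)[C@H](Br)CC[C@]2(C)[C@@H]1CCC(=O)[C@H]2CCO[Si](c1ccccc1)(c1ccccc1)C(C)(C)C | intermediate
30 | tert-butyl{2-[(3R,5S,9R,10S)-3-bromo-4,4,10-trimethyl-8-methylenedecalin-9-yl]ethoxy}diphenylsilane | CC1(C)[C@H](Br)CC[C@]2(C)[C@@H]1CCC(=C)[C@H]2CCO[Si](c1ccccc1)(c1ccccc1)C(C)(C)C | intermediate
31 | (3R,5S,8S,9S,10R)-3-bromo-9-[2-(tert-butyldiphenylsilyloxy)ethyl]-4,4,10-trimethylspiro[decalin-8,2′-oxirane] (8,17-epoxide, oxygen anti to the C10 methyl) | CC1(C)[C@H](Br)CC[C@]2(C)[C@@H]1CC[C@@]1(CO1)[C@H]2CCO[Si](c1ccccc1)(c1ccccc1)C(C)(C)C | intermediate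
32 | (3R,5S,8S,9S,10R)-3-bromo-9-[2-(tert-butyldiphenylsilyloxy)ethyl]-4,4,8,10-tetramethyldecalin-8-ol (OH equatorial) | CC1(C)[C@H](Br)CC[C@]2(C)[C@@H]1CC[C@](C)(O)[C@H]2CCO[Si](c1ccccc1)(c1ccccc1)C(C)(C)C | intermediate
33 | allyl bromide | C=CCBr | starting material
34 | {2-[(3R,5S,8S,9S,10R)-8-allyloxy-3-bromo-4,4,8,10-tetramethyldecalin-9-yl]ethoxy}(tert-butyl)diphenylsilane | CC1(C)[C@H](Br)CC[C@]2(C)[C@@H]1CC[C@](C)(OCC=C)[C@H]2CCO[Si](c1ccccc1)(c1ccccc1)C(C)(C)C | intermediate
35 | 2-[(3R,5S,8S,9S,10R)-8-allyloxy-3-bromo-4,4,8,10-tetramethyldecalin-9-yl]ethanol | CC1(C)[C@H](Br)CC[C@]2(C)[C@@H]1CC[C@](C)(OCC=C)[C@H]2CCO | intermediate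
36 | (3R,5S,8S,9S,10R)-8-allyloxy-3-bromo-9-(2-iodoethyl)-4,4,8,10-tetramethyldecalin | CC1(C)[C@H](Br)CC[C@]2(C)[C@@H]1CC[C@](C)(OCC=C)[C@H]2CCI | intermediate
37 | isopropenylmagnesium bromide | CC(=C)[Mg]Br | starting material
38 | (3R,5S,8S,9S,10R)-8-allyloxy-3-bromo-4,4,8,10-tetramethyl-9-(3-methylbut-3-enyl)decalin | CC1(C)[C@H](Br)CC[C@]2(C)[C@@H]1CC[C@](C)(OCC=C)[C@H]2CCC(C)=C | intermediate
39 | (3R,5S,8S,9S,10R,13Z)-3-bromo-8,15-epoxylabd-13-ene | CC1(C)[C@H](Br)CC[C@]2(C)[C@@H]1CC[C@]1(C)OC/C=C(C)\CC[C@@H]21 | intermediate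
40 | (3R,5S,8S,9S,10R,13S,14R)-3-bromo-8,15:13,14-diepoxylabdane | CC1(C)[C@H](Br)CC[C@]2(C)[C@@H]1CC[C@]1(C)OC[C@H]3O[C@@]3(C)CC[C@@H]21 | target

**Counts**

Total step count: 27. Longest linear sequence: 27 steps (1 to 40; the route is fully linear).

**Steps most likely to fail**

Step 10. The ring closure may leak into ortho attack at C4, intermolecular O-allylation or reversible ionisation of the product, or it may proceed with poor enantioselection. The fallback sets out from 13 and returns at 18, making C9–C10 by oxidative dearomatisation instead. Wittig olefination of 13 with the ylide from (2-trimethylsilylethyl)triphenylphosphonium iodide (n-BuLi, THF) would give the (Z)-allylsilane silyl ether F1. Bu4NF/AcOH would then free the phenol allylsilane F2. PhI(OAc)2 in (CF3)2CHOH at −20 °C would generate the phenoxonium ion, which the allylsilane traps at the para carbon with loss of silicon; para-allylation of 4-alkylphenols by allylsilanes under hypervalent-iodine oxidation is known. This gives the racemic dienone F3, and preparative chromatography on a chiral stationary phase would deliver 18.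

Step 22. Alkylation of the very hindered tertiary alkoxide may stall, and prolonged exposure to base invites silyl migration or slow loss of HBr. The fallback sets out from 32 and returns at 34, building the ether by carbene O–H insertion, which tolerates hindered tertiary alcohols. Ethyl diazoacetate with Rh2(OAc)4 in CH2Cl2 should give the alkoxyacetate F4. i-Bu2AlH at −78 °C should give the alkoxyacetaldehyde F5. Methylenation with Ph3P=CH2 then gives 34.

Step 27. Facial selectivity may be poor or reversed if the oxocene populates a conformer that exposes the other olefin face. The fallback sets out from 39 and returns at 40, delivering oxygen by anti addition. NBS in aqueous THF should put the bromonium ion on the face the peracid prefers, with water opening at the more substituted C13 from the opposite face to give the bromohydrin F6. K2CO3 in MeOH then closes it with inversion at C14 to 40.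

**Further compounds**

F1 | step 10 | {3-[2-(2-[(Z)-3-(trimethylsilyl)prop-1-enyl]-1,3-dioxolan-2-yl)ethyl]-2,4-dimethylphenoxy}triisopropylsilane | Cc1ccc(O[Si](C(C)C)(C(C)C)C(C)C)c(C)c1CCC1(OCCO1)/C=C\C[Si](C)(C)C
F2 | step 10 | 2,4-dimethyl-3-[2-(2-[(Z)-3-(trimethylsilyl)prop-1-enyl]-1,3-dioxolan-2-yl)ethyl]phenol | Cc1ccc(O)c(C)c1CCC1(OCCO1)/C=C\C[Si](C)(C)C
F3 | step 10 | racemic 8,8-ethylenedioxy-4,10-dimethyl-9-vinyldecalin-1,4-dien-3-one (18 and its mirror image) | CC1=C2CCC3(OCCO3)[C@@H](C=C)[C@]2(C)C=CC1=O.CC1=C2CCC3(OCCO3)[C@H](C=C)[C@@]2(C)C=CC1=O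
F4 | step 22 | ethyl {[(3R,5S,8S,9S,10R)-3-bromo-9-[2-(tert-butyldiphenylsilyloxy)ethyl]-4,4,8,10-tetramethyldecalin-8-yl]oxy}acetate | CC1(C)[C@H](Br)CC[C@]2(C)[C@@H]1CC[C@](C)(OCC(=O)OCC)[C@H]2CCO[Si](c1ccccc1)(c1ccccc1)C(C)(C)C
F5 | step 22 | {[(3R,5S,8S,9S,10R)-3-bromo-9-[2-(tert-butyldiphenylsilyloxy)ethyl]-4,4,8,10-tetramethyldecalin-8-yl]oxy}acetaldehyde | CC1(C)[C@H](Br)CC[C@]2(C)[C@@H]1CC[C@](C)(OCC=O)[C@H]2CCO[Si](c1ccccc1)(c1ccccc1)C(C)(C)C
F6 | step 27 | 3,14-dibromo-8,15-epoxylabdan-13-ol (bromohydrin with C13–OH on the target epoxide face and C14–Br anti to it) | CC1(C)[C@H](Br)CC[C@]2(C)[C@@H]1CC[C@]1(C)OC[C@H](Br)[C@@](C)(O)CC[C@@H]21
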